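The route rests on disconnecting the C4a–C5 bond of ring A. Ring A (C4a, C5, C6, C7, C8, C8a) carries oxygen on C5, C7 and C8a in the 1,3,5-pattern of a folded polyketide, and C4a is at the same time the α-carbon of the ring B pyranone carbonyl. A preformed 4-pyranone therefore serves as ring B and as the nucleophile: in one operation its lithium dienolate acylates C4a with a side-chain ester, closing and aromatizing ring A. The precursor is a 2,6-disubstituted 4-pyranone bearing the pentacosyl chain and a four-carbon (E)-3-methoxybut-2-enoate arm whose CH2 and ester lie cis.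

Key step: step 4

Remark on the chemistry: should step 3 give part of the enol ether with its double bond toward ring B, the mixture can be carried on, because deprotonation in step 4 leads to the same delocalized anion.

Step 1
Reactants: 1 2,6-dimethyl-4H-pyran-4-one; 2 1-bromotetracosane
Product: 3 2-methyl-6-pentacosyl-4H-pyran-4-one
Conditions: LiN(SiMe3)2 (3 equiv), 1 (3 equiv), THF, −78 °C; then 2 (1 equiv), DMPU, −78 → 25 °C; aq. NH4Cl
Reagents that add atoms: none
Why: Lateral deprotonation of a ring methyl group gives a lithium dienolate that should be alkylated at its exocyclic carbon by the primary bromide (SN2 alkylation of a vinylogous enolate), the excess of cheap 1 holding back double alkylation.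

Step 2
Reactants: 3 2-methyl-6-pentacosyl-4H-pyran-4-one; 4 methyl malonyl chloride (methyl 3-chloro-3-oxopropanoate)
Product: 5 methyl 3-oxo-4-(4-oxo-6-pentacosyl-4H-pyran-2-yl)butanoate
Conditions: 3 (2 equiv), LiN(SiMe3)2 (2 equiv), THF, −78 °C; then 4 (1 equiv), −78 → −40 °C; 1 M HCl; unreacted 3 recovered
Reagents that add atoms: none
Why: The hindered amide should remove a proton from the unhindered methyl group rather than from the chain CH2 (kinetic lateral deprotonation), and the lithium dienolate is then acylated at carbon by the acid chloride in a Claisen-type acylation, the second equivalent of dienolate taking up the acidic proton of 5.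

Step 3
Reactants: 5 methyl 3-oxo-4-(4-oxo-6-pentacosyl-4H-pyran-2-yl)butanoate; 6 trimethyl orthoformate
Product: 8 methyl (E)-3-methoxy-4-(4-oxo-6-pentacosyl-4H-pyran-2-yl)but-2-enoate, via dimethyl ketal 7 (not isolated)
Conditions: 6 (5 equiv), cat. H2SO4, MeOH/CH2Cl2, 25 → 45 °C; Et3N
Reagents that add atoms: none
Why: Acid-catalysed ketalization of the ketone by the orthoformate and loss of methanol toward the ester should give the push-pull β-methoxyacrylate as its thermodynamic E isomer, which places the CH2 cis to the ester (enol ether formation from a β-keto ester).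

Step 4
Reactants: 8 methyl (E)-3-methoxy-4-(4-oxo-6-pentacosyl-4H-pyran-2-yl)but-2-enoate
Product: 10 5-hydroxy-7-methoxy-2-pentacosyl-4H-chromen-4-one, via 4aH-dienone tautomer 9 (not isolated)
Conditions: LiN(SiMe3)2 (2.2 equiv), THF (0.01 M), −20 → 60 °C; 1 M HCl
Reagents that add atoms: none
Why: Proposed new method: LiN(SiMe3)2 removes a proton from the doubly activated C8 methylene of 8, giving an anion shared by the pyranone (C8, C4a, O at C4) and the acrylate; C4a adds to the ester carbonyl C5 (equally a 6π closure of the C4a=C8a/C8=C7/C6=C5 trienolate), methoxide is expelled, and dienone 9 tautomerizes to the chelated phenoxide of 10, which makes the sequence irreversible. The closest known reaction type is the biomimetic Claisen (Dieckmann) cyclization of 3,5,7-triketo esters to acylphloroglucinols, together with the α-acylation of vinylogous ester dienolates. Ring A closes in a 6-(enolexo)-exo-trig mode by forming the C4a–C5 bond. No stereocentre survives, since C4a of 9 becomes aromatic. The selectivity required is carbon acylation at C4a rather than an aldol-type closure, O-acylation or intermolecular condensation: C4a is the only nucleophilic atom that reaches C5 through a six-membered transition state, the E enol ether keeps C8 and C5 cis, the intact pyranone offers no free ketone, and high dilution disfavours bimolecular paths.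

Step 5
Reactants: 10 5-hydroxy-7-methoxy-2-pentacosyl-4H-chromen-4-one
Product: 11 5,7-dihydroxy-2-pentacosyl-4H-chromen-4-one
Conditions: BBr3 (5 equiv), CH2Cl2, −78 → 25 °C; then H2O
Reagents that add atoms: none
Why: BBr3 binds the 7-methoxy oxygen, bromide removes the methyl group by SN2 and hydrolysis of the aryl borate frees the second phenol, while ring B and the alkyl chain are inert (Lewis acid demethylation of an aryl methyl ether).

Compound list
1 | 2,6-dimethyl-4H-pyran-4-one | Cc1cc(=O)cc(C)o1 | starting material
2 | 1-bromotetracosane | CCCCCCCCCCCCCCCCCCCCCCCCBr | starting material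
3 | 2-methyl-6-pentacosyl-4H-pyran-4-one | CCCCCCCCCCCCCCCCCCCCCCCCCc1cc(=O)cc(C)o1 | intermediate
4 | methyl malonyl chloride (methyl 3-chloro-3-oxopropanoate) | COC(=O)CC(=O)Cl | starting material
5 | methyl 3-oxo-4-(4-oxo-6-pentacosyl-4H-pyran-2-yl)butanoate | CCCCCCCCCCCCCCCCCCCCCCCCCc1cc(=O)cc(CC(=O)CC(=O)OC)o1 | intermediate
6 | trimethyl orthoformate | COC(OC)OC | starting material
7 | methyl 3,3-dimethoxy-4-(4-oxo-6-pentacosyl-4H-pyran-2-yl)butanoate (dimethyl ketal, not isolated) | CCCCCCCCCCCCCCCCCCCCCCCCCc1cc(=O)cc(CC(OC)(OC)CC(=O)OC)o1 | intermediate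
8 | methyl (E)-3-methoxy-4-(4-oxo-6-pentacosyl-4H-pyran-2-yl)but-2-enoate (CH2 and ester cis) | CCCCCCCCCCCCCCCCCCCCCCCCCc1cc(=O)cc(C/C(OC)=C\C(=O)OC)o1 | intermediate
9 | 7-methoxy-2-pentacosyl-4aH-chromene-4,5-dione (racemic at C4a, keto tautomer of 10, not isolated) | CCCCCCCCCCCCCCCCCCCCCCCCCC1=CC(=O)C2C(=O)C=C(OC)C=C2O1 | intermediate
10 | 5-hydroxy-7-methoxy-2-pentacosyl-4H-chromen-4-one | CCCCCCCCCCCCCCCCCCCCCCCCCc1cc(=O)c2c(O)cc(OC)cc2o1 | intermediate
11 | 5,7-dihydroxy-2-pentacosyl-4H-chromen-4-one | CCCCCCCCCCCCCCCCCCCCCCCCCc1cc(=O)c2c(O)cc(O)cc2o1 | target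

Total step count: 5. Longest linear sequence: 5 steps (1 → 3 → 5 → 8 → 10 → 11).

Steps most likely to fail

Step 4. The anion of 8 may be too stabilized, and the ester too strongly deactivated by the β-methoxy group, for ring closure to outrun intermolecular conjugate addition or slow decomposition on heating. The fallback uses known chemistry and buys ring A instead of folding it. It sets out from 2: purchased 5,7-dimethoxy-2-methyl-4H-chromen-4-one (Cc1cc(=O)c2c(OC)cc(OC)cc2o1) is deprotonated at its 2-methyl group with LiN(i-Pr)2 in THF at −78 °C, and the lateral dienolate is alkylated with 2 (DMPU, −78 → 0 °C) to give 5,7-dimethoxy-2-pentacosyl-4H-chromen-4-one F1. BBr3 in CH2Cl2 (25 → 40 °C) should then cleave both methyl ethers, and the sequence comes back to the route at 11.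

Step 2. Proton transfer from the acidic acid chloride or from the product may quench the dienolate (ketene formation, stalled conversion), acylation may go to oxygen, and some deprotonation may occur at the chain CH2. The fallback sets out from 3 and replaces direct malonylation by carboxylation and two-carbon extension. The lateral lithium dienolate of 3 (LiN(SiMe3)2, THF, −78 °C) is trapped with CO2, a non-enolizable electrophile that reacts at carbon, to give 2-(4-oxo-6-pentacosyl-4H-pyran-2-yl)acetic acid F2. Activation with 1,1'-carbonyldiimidazole in THF at 25 °C gives 2-[2-(1H-imidazol-1-yl)-2-oxoethyl]-6-pentacosyl-4H-pyran-4-one F3, which is treated in the same flask with Mg(O2CCH2CO2Me)2 (decarboxylative Claisen chain extension). Mild acid work-up brings the sequence back to the route at 5.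

Step 1. The SN2 reaction with the poorly soluble long-chain bromide may be slow enough for double alkylation and self-condensation of the dienolate to compete. The fallback sets out from 1 and alkylates an open-chain form in which only one terminus is activated. Aqueous Ba(OH)2 opens 1 to heptane-2,4,6-trione F4. Its trianion (LiN(i-Pr)2, 3 equiv, THF, 0 °C) should be alkylated at the terminal, most basic carbon by 2 to give hentriacontane-2,4,6-trione F5. Cyclodehydration in cold concentrated H2SO4 closes the pyranone and returns to the route at 3.

Further compounds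
F1 | step 4 | 5,7-dimethoxy-2-pentacosyl-4H-chromen-4-one | CCCCCCCCCCCCCCCCCCCCCCCCCc1cc(=O)c2c(OC)cc(OC)cc2o1
F2 | step 2 | 2-(4-oxo-6-pentacosyl-4H-pyran-2-yl)acetic acid | CCCCCCCCCCCCCCCCCCCCCCCCCc1cc(=O)cc(CC(=O)O)o1
F3 | step 2 | 2-[2-(1H-imidazol-1-yl)-2-oxoethyl]-6-pentacosyl-4H-pyran-4-one | CCCCCCCCCCCCCCCCCCCCCCCCCc1cc(=O)cc(CC(=O)n2ccnc2)o1
F4 | step 1 | heptane-2,4,6-trione | CC(=O)CC(=O)CC(C)=O
F5 | step 1 | hentriacontane-2,4,6-trione | CCCCCCCCCCCCCCCCCCCCCCCCCC(=O)CC(=O)CC(C)=O
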